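A leftover starts me off: at the last reading L still stands at 12.3 % in the green run and 11.1 % in the teal run, both with 0.95 equiv of X, while with 1.9 equiv in the grey run L falls lower, to 2.2 %. So I treat X as the limiting reagent in the first two runs.

| flask | L | X | remark | time |
|---|---|---|---|---|
| green | 0.067 M | 0.95 equiv | run made earlier |  |
| teal | 0.15 M | 0.95 equiv | run made earlier |  |
| grey | 0.10 M | 1.9 equiv | run made earlier |  |
| flask | 0.10 M | 0.950 equiv |  | 3.0 h |

| run | time / h | E / % | G / % | Z / % | L / % |
|---|---|---|---|---|---|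
| green | 0.250 | 1.0 | 25.4 | 6.4 | 66.6 |
| green | 0.667 | 14.1 | 35.3 | 12.8 | 38.0 |
| green | 1.50 | 32.7 | 32.0 | 15.6 | 19.6 |
| green | 4.00 | 46.1 | 28.0 | 16.1 | 12.3 |
| teal | 0.417 | 10.4 | 24.5 | 17.2 | 50.4 |
| teal | 1.33 | 37.7 | 26.7 | 19.2 | 18.5 |
| teal | 2.50 | 43.4 | 25.5 | 13.7 | 12.9 |
| teal | 4.00 | 45.5 | 26.0 | 18.2 | 11.1 |
| grey | 0.250 | 6.1 | 16.6 | 15.2 | 64.0 |
| grey | 0.667 | 26.1 | 14.3 | 26.3 | 32.3 |
| grey | 1.50 | 56.7 | 7.3 | 26.7 | 9.0 |
| grey | 4.00 | 72.3 | 2.6 | 25.3 | 2.2 |

(each reading ± 1 percentage point)

* the largest share of what was charged as L, at 3.0 h belongs to (Z / E / G / L)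
* the largest share itself, whichever of these holds it, in percent of the L charged

The bench rule says one equivalent of X gives one of product. But Z and E together read 62.2 % in the green run and 63.7 % in the teal run. So I define the take, Z plus E as a fraction of the L charged, per equivalent of X charged, over those two last readings: 0.663, not one.

The border shows in the grey run. There the take promises 126 % of the L charged, but the reading is less, 97.6 %, and the ratio to its X falls to 0.514. So the take is a figure read from the two runs with 0.95 equiv of X, and it stops working at 1.9 equiv, where L is down to 2.2 %.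

The flask has 0.950 equiv of X, like the green and teal runs, and its L of 0.10 M lies between their 0.067 M and 0.15 M, so I expect Z plus E near 62.9 %. With E's part as in those readings, that puts E near 45.8 % if the flask has stalled by 3.0 h. The forecast says E at 44 %, between 41.5 % and 46.5 %: “That points to X running out”.

The flask gives E at 45.1 %.

    X → D (k = 0.00289 s⁻¹)
    Z ⇌ E (K = 2.90, k = 8.64 × 10⁻⁴ s⁻¹)
    G + J → Z (k = 0.0152 L mol⁻¹ s⁻¹)
    L ⇌ G (K = 2.28, k = 5.20 × 10⁻⁴ s⁻¹)
    X → J (k = 0.00543 s⁻¹)
    Z → Q (k = 1.06 × 10⁻⁶ s⁻¹)

X in the flask stands at 0 % of its charge at 3.00 h, and the flask's own take is 0.642. In the neighbour flask with L at 0.025 M, the equivalents and time held, E is 35.2 % and Z 13.8 %, which is 14 percentage points short of what the take promises, and J there stands at 0.00322 M, or 12.9 % of its L.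

(The data come from a simulation with made-up constants; scatter was added.)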